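Compound numbers are those of the steps and of the compound list (1–14). Locants C1–C8a refer to the tetralin of the target (ring A aromatic, ring B saturated); primed locants refer to its naphthalene (rings C and D).

## Analysis of the target

The target is a 1,2,3,4-tetrahydronaphthalen-1-ol with a methoxy group at C5 and a 4-hydroxy-5-methoxynaphthalen-1-yl unit at C4, so the two bicyclic halves meet at one sp3 carbon, the diarylmethine C4. The two stereocentres, the benzylic carbinol C1 and C4, are both S, which places the hydroxyl and the naphthyl group cis on ring B. They stand 1,4 to each other across two methylene groups, so neither steers the other strongly. The sensitive sites are the free 1-naphthol with a para benzylic C4–H (easily oxidised to a p-quinone methide), the benzylic alcohol at C1 (ionisation or elimination in acid) and the doubly benzylic C4–H. C4 is crowded on both sides, by the peri C5 methoxy group and by the peri C8'–H, and it has to be made as one enantiomer without a heteroatom to help. The bond from C4 into ring A ends at C4a, the carbon between C5–OMe and the ring-fusion carbon C8a. A cationic closure of a 3-methoxyphenyl precursor would go to the open position para to the methoxy group and give the 7-methoxy isomer. The strategy rests on this C4–C4a bond: C4a can be marked by a bromine already present in aldehyde 1, and C4 can be a benzylic chloride that passes through a planar radical on nickel. Ring B, the regiochemistry at C4a and the configuration at C4 are then all decided in one ring closure, with the naphthalene taken ready-made from the symmetric diol 5.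

## Retrosynthetic reasoning

**14 back to 12.** The last operations only unmask oxygen. The naphthol of 14 is carried as a pivalate and the C1 hydroxyl as a tert-butyldimethylsilyl ether, leading back through alcohol 13 to the protected tetralin 12. The ester is preferred to an ether on the naphthol because it lowers the donor strength of the naphthalene, which matters for the benzylic halide earlier on, and because mild base removes it. The silyl ether is inert to organomagnesium and low-valent nickel reagents and adds bulk next to ring B. Forward, the two cleavages must leave both benzylic centres untouched and keep air away from the naphtholate.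

**12 back to 11.** The C4–C4a bond is cut. This is the only ring B bond whose formation can also create the C4 stereocentre and whose aromatic terminus can be fixed by a halogen. Cutting C1–C8a instead would leave the diarylmethine to be made acyclically, and cutting C4–C1' would require an enantioselective arylation of a preformed tetralin. The cut gives the open-chain bromide/chloride 11, in which C4 need not be configured. Forward, a reductive nickel coupling has to join the two electrophilic carbons, close the six-membered ring, converge both C4 epimers and select the face that gives the cis product.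

**11 back to 10.** The C4–Cl bond is traced to the C4–OH of carbinol 10. Nothing stereochemical is asked of this step, only that the chloride forms without ionisation.

**10 back to 4 and 8.** The C4–C1' bond is cut between an aldehyde carbon and an aryl nucleophile, giving aldehyde 4 and the arylmagnesium species 9, which comes from iodide 8. This is the convergent joint: it unites the two halves at the carbon whose configuration is settled later, so an uncontrolled addition is acceptable. Forward, the organometallic must carry an aryl ester, which calls for a halogen–magnesium exchange at low temperature.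

**4 back to 1.** The formyl carbon of 4 is removed (hydroformylation of the terminal alkene of 3), the silyl group is taken off to give 2, and the C1–C2 bond is cut as an asymmetric allylation of 1. This sets C1 in the first step, from the aldehyde that already has bromine and methoxy in the 2,3-relationship required for C4a and C5. Three steps give the four-carbon chain with both termini differentiated.

**8 back to 5.** The pivalate of 8 is removed to give iodonaphthol 7, the C–I bond is traced to electrophilic iodination of naphthol 6 para to its free hydroxyl, and 6 to mono-methylation of diol 5. The symmetry of 5 removes any question of which oxygen is methylated. The iodination must take place while the hydroxyl is still free, because only then does the hydroxyl-bearing ring outrank the methoxy-bearing ring.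

## Alternatives that were turned down

**Alternative 1:** The disconnection is a C4–O bond: the target skeleton is carried at a higher oxidation level as the 1,4-oxygen-bridged compound A1. Forward, Ag2O would oxidise the free naphthol A2 (either C4 epimer) to the p-quinone methide A3, and the C1 hydroxyl would add to C4 to close a 7-oxabicyclo[2.2.1]heptane.
- In its favour: the bridge can only form on the face of the C1 oxygen, so both C4 epimers of A2 converge on one stereoisomer without a chiral catalyst. On certainty of relative configuration at this stage it is stronger than the chosen route.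
- Against it: A1 is not the target. C4 is now quaternary, and the C4–O bond must be cleaved reductively with hydride entering anti to the oxygen (inversion) to give the cis product. Under ionising conditions A1 reverts to the planar quinone-methide-like cation, and internal delivery from the C1 alkoxide would give trans. The same bridging oxygen is also benzylic at C1, so hydrogenolysis could remove the wrong C–O bond.
- It does not address the C4–C4a regiochemistry at all, since A2 must first be assembled by other means, and it adds an oxidation and a reduction on an unprotected, oxidation-prone naphthol.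
- The chosen route offers instead a single step that makes the C4–C4a bond, ring B and the C4 configuration, with the naphthol masked throughout.

**Alternative 2:** The disconnection is C1'–C8a' and C4'–C4a': ring C is built late by a Diels–Alder reaction of the tetralinyl furan A5 with 3-methoxybenzyne A6 to give the oxabicyclic adduct A4, which acid would then isomerise to the 1-naphthol.
- In its favour: two C–C bonds form in one convergent step, and the furan is a small, robust stand-in for the naphthol. It avoids both the peri-hindered naphthyl organometallic and the easily ionised naphthylmethyl chloride, and on these two points it is stronger than the chosen route.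
- Against it: an unsymmetrical aryne and a 2-substituted furan combine with weak regiocontrol, yet the methoxy group must end up peri to the unsubstituted bridgehead. The acid-promoted opening of A4 passes through a cation at C1', next to the C4 stereocentre and in a molecule with an acid-labile benzylic silyl ether at C1.
- The tetralin ring and the C4 stereocentre of A5 would still have to be made by another method, so the step solves neither the C4–C4a regiochemistry nor the stereochemistry.
- It costs at least two steps more than using the intact naphthalene of 5, whose symmetry settles the oxygenation pattern without a regiochemical gamble.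

**Alternative 3:** The disconnection is C8a–C1 and C1–C2, with CO as C1. The alkene A8 would be hydroborated to the alkylborane A9; Pd(PPh3)4 would insert into the C8a–Br bond, take up CO and couple with the B-alkyl group to close ring B as the tetralone A7. Reduction of the ketone would then set C1.
- In its favour: C1 is set last by reduction of a 4-aryl-1-tetralone, which can be placed under reagent control, and neither a C1 protecting group nor a benzylic chloride is needed. On C1 control and on freedom from any matched/mismatched question it is stronger than the chosen route.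
- Against it: the key step creates no stereocentre. C4 must already be enantiopure in the acyclic A8, a diarylmethine carrying a di-ortho-substituted bromoanisole and a 1-naphthyl group, for which no reliable asymmetric construction is in sight.
- The doubly benzylic, allylic C–H of A8 invites alkene migration into conjugation, which would erase C4.
- Direct B-alkyl coupling without CO would close a five-membered ring, and CO slows insertion at the hindered bromide.
- The chosen route offers instead a ring closure that starts from a racemic C4 and converges it to one configuration.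

Key step: step 9

Assumption: the (S,S)-enantiomer of the bis(oxazoline) ligand is taken to be the one whose facial preference at C4 is matched with the (1S)-silyloxy centre for the cis (4S) product; should the sense be opposite, the (R,R)-ligand takes its place with no other change.

## Route

Step 1
Reactants: 1 2-bromo-3-methoxybenzaldehyde
Product: 2 (1S)-1-(2-bromo-3-methoxyphenyl)but-3-en-1-ol
Conditions: (−)-Ipc2B(allyl), Et2O, −78 °C; then NaOH, H2O2, 0 °C → rt
Reagents that add atoms: (−)-B-allyldiisopinocampheylborane [from (+)-α-pinene], C=CCB([C@@H]1C[C@@H]2C[C@H]([C@H]1C)C2(C)C)[C@@H]1C[C@@H]2C[C@H]([C@H]1C)C2(C)C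
Why: Brown allylation through a closed chair-like six-membered transition state; the reagent from (+)-α-pinene should add to the Si face of 1 as it does with benzaldehyde, which here corresponds to the (S)-carbinol (O > aryl > allyl carbon). The aryl bromide is inert to the borane and to the oxidative work-up.

Step 2
Reactants: 2 (1S)-1-(2-bromo-3-methoxyphenyl)but-3-en-1-ol
Product: 3 tert-butyl{[(1S)-1-(2-bromo-3-methoxyphenyl)but-3-en-1-yl]oxy}dimethylsilane
Conditions: TBSOTf, 2,6-lutidine, CH2Cl2, 0 °C
Reagents that add atoms: tert-butyldimethylsilyl trifluoromethanesulfonate, CC(C)(C)[Si](C)(C)OS(=O)(=O)C(F)(F)F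
Why: O-silylation with a silyl triflate, chosen because the benzylic hydroxyl is flanked by the ortho bromine; C1 is not touched.

Step 3
Reactants: 3 tert-butyl{[(1S)-1-(2-bromo-3-methoxyphenyl)but-3-en-1-yl]oxy}dimethylsilane
Product: 4 (4S)-4-(2-bromo-3-methoxyphenyl)-4-(tert-butyldimethylsilyloxy)butanal
Conditions: Rh(acac)(CO)2 (1 mol %), BIPHEPHOS (2 mol %), CO/H2 (1:1, 5 bar), toluene, 60 °C
Reagents that add atoms: carbon monoxide, [C-]#[O+]
Why: Rhodium-catalysed hydroformylation; the wide-bite-angle bisphosphite places the formyl group on the terminal carbon of the monosubstituted alkene. The aryl bromide and the silyl ether do not react under neutral syngas conditions, and no stereocentre is formed.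

Step 4
Reactants: 5 naphthalene-1,8-diol
Product: 6 8-methoxynaphthalen-1-ol
Conditions: MeI (1.05 equiv), K2CO3, acetone, reflux
Reagents that add atoms: iodomethane, CI
Why: Williamson mono-O-methylation; after the first methylation the remaining hydroxyl is held in a hydrogen bond to the peri methoxy oxygen and is much less acidic and nucleophilic, so the second methylation should be slow.

Step 5
Reactants: 6 8-methoxynaphthalen-1-ol
Product: 7 4-iodo-8-methoxynaphthalen-1-ol
Conditions: NIS (1.0 equiv), TsOH·H2O (10 mol %), MeCN, 0 °C, dark
Reagents that add atoms: N-iodosuccinimide, O=C1CCC(=O)N1I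
Why: Electrophilic aromatic iodination; the free hydroxyl is the stronger donor and its hydrogen bond ties up a lone pair of the methoxy oxygen, so the hydroxyl-bearing ring should react. Acid-catalysed NIS iodination of phenols favours the para position, here C4.

Step 6
Reactants: 7 4-iodo-8-methoxynaphthalen-1-ol
Product: 8 4-iodo-8-methoxynaphthalen-1-yl pivalate
Conditions: PivCl, Et3N, DMAP (10 mol %), CH2Cl2, 0 °C → rt
Reagents that add atoms: pivaloyl chloride, CC(C)(C)C(Cl)=O
Why: DMAP-catalysed O-acylation of the naphthol; the acylpyridinium intermediate should overcome the hindrance of the peri methoxy group.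

Step 7
Reactants: 8 4-iodo-8-methoxynaphthalen-1-yl pivalate; 4 (4S)-4-(2-bromo-3-methoxyphenyl)-4-(tert-butyldimethylsilyloxy)butanal
Product: 10 (4S)-4-(2-bromo-3-methoxyphenyl)-4-(tert-butyldimethylsilyloxy)-1-[5-methoxy-4-(pivaloyloxy)naphthalen-1-yl]butan-1-ol as both C1 epimers, via arylmagnesium chloride 9 (not isolated)
Conditions: iPrMgCl·LiCl (1.1 equiv), THF, −40 °C; then 4, −40 → −10 °C; aq. NH4Cl
Reagents that add atoms: none
Why: Iodine–magnesium exchange with the LiCl-activated isopropyl Grignard reagent is fast at −40 °C, where the aryl ester and the aryl bromide of 4 are left alone, and the arylmagnesium species then adds to the aldehyde (Grignard addition). The new carbinol centre forms without control, which is acceptable because step 9 erases it.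

Step 8
Reactants: 10 (4S)-4-(2-bromo-3-methoxyphenyl)-4-(tert-butyldimethylsilyloxy)-1-[5-methoxy-4-(pivaloyloxy)naphthalen-1-yl]butan-1-ol as both C1 epimers
Product: 11 (1S)-1-(2-bromo-3-methoxyphenyl)-1-(tert-butyldimethylsilyloxy)-4-chloro-4-[5-methoxy-4-(pivaloyloxy)naphthalen-1-yl]butane as both C4 epimers
Conditions: SOCl2 (1.3 equiv), 2,6-lutidine (1.5 equiv), CH2Cl2, −20 → 0 °C; rapid filtration through deactivated silica, used at once
Reagents that add atoms: thionyl chloride, ClS(Cl)=O
Why: Chlorodehydroxylation through the chlorosulfite; lutidine buffers the HCl so that the silyl ether survives. Either stereochemical course is acceptable, and the pivalate lowers the donor strength of the naphthalene enough that the chloride should persist until it is used.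

Step 9
Reactants: 11 (1S)-1-(2-bromo-3-methoxyphenyl)-1-(tert-butyldimethylsilyloxy)-4-chloro-4-[5-methoxy-4-(pivaloyloxy)naphthalen-1-yl]butane as both C4 epimers
Product: 12 (1S,4S)-1-(tert-butyldimethylsilyloxy)-5-methoxy-4-[5-methoxy-4-(pivaloyloxy)naphthalen-1-yl]-1,2,3,4-tetrahydronaphthalene (cis)
Conditions: NiCl2(dme) (10 mol %), (S,S)-4-heptyl-BiOX [(4S,4'S)-4,4'-di(heptan-4-yl)-4,4',5,5'-tetrahydro-2,2'-bioxazole] (12 mol %), Mn powder (3 equiv), NaI (0.5 equiv), TMSCl (0.2 equiv), 1,4-dioxane/DMA, 0.02 M, rt
Reagents that add atoms: none
Why: Mn reduces the divalent nickel precatalyst to a zerovalent nickel–bis(oxazoline) species that inserts into the C4a–Br bond; a monovalent nickel halide then abstracts chlorine from C4 to give a planar naphthylmethyl radical, the arylnickel centre of the same molecule captures it to give a trivalent aryl(alkyl)nickel species, and C(sp2)–C(sp3) reductive elimination forms C4–C4a. The closest known reaction type is the nickel-catalysed enantioconvergent reductive cross-coupling of aryl halides with secondary benzylic chlorides to 1,1-diarylalkanes, run here within one molecule. Ring B closes in a 6-exo sense by reductive elimination from a seven-membered nickelacycle (Ni, C4a, C8a, C1, C2, C3, C4), not by radical attack on the arene. Because C4 passes through the radical, both epimers of 11 converge, and the new C4 centre is set by the chiral ligand on nickel at radical capture and reductive elimination, with the C1 silyloxy centre as a second, weaker control element that has to be matched. Regiochemistry needs no selection, since the bromine marks C4a between C5–OMe and C8a. Chemoselectivity for C–Br over the naphthyl C–O bond of the pivalate rests on the nitrogen ligand and room temperature, under which aryl esters are not activated, and the pivalate keeps the chloride from ionising before nickel reaches it. The required cis selectivity corresponds to a product half-chair with the C4 naphthyl group pseudoaxial, away from the peri C5 methoxy group, and the C1 silyloxy group pseudoequatorial; dilution keeps the capture intramolecular.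

Step 10
Reactants: 12 (1S,4S)-1-(tert-butyldimethylsilyloxy)-5-methoxy-4-[5-methoxy-4-(pivaloyloxy)naphthalen-1-yl]-1,2,3,4-tetrahydronaphthalene (cis)
Product: 13 4-[(1S,4S)-4-hydroxy-8-methoxy-1,2,3,4-tetrahydronaphthalen-1-yl]-8-methoxynaphthalen-1-yl pivalate
Conditions: TBAF (1.5 equiv), AcOH (1.5 equiv), THF, 0 °C → rt
Reagents that add atoms: none
Why: Fluoride-induced cleavage of the Si–O bond; the acetic acid buffer keeps the medium from becoming basic enough to open the aryl ester or disturb the benzylic centres, and neither stereocentre is involved.

Step 11
Reactants: 13 4-[(1S,4S)-4-hydroxy-8-methoxy-1,2,3,4-tetrahydronaphthalen-1-yl]-8-methoxynaphthalen-1-yl pivalate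
Product: 14 (1S,4S)-4-(4-hydroxy-5-methoxynaphthalen-1-yl)-5-methoxy-1,2,3,4-tetrahydronaphthalen-1-ol
Conditions: K2CO3 (1.5 equiv), degassed MeOH, rt → 40 °C, Ar; aq. NH4Cl
Reagents that add atoms: none
Why: Base-mediated transesterification of the aryl pivalate, which is far more labile than an alkyl pivalate because the naphtholate is a good leaving group; argon protects the oxidisable 4-alkyl-1-naphtholate, and no stereocentre is touched.

## Compound list

1 | 2-bromo-3-methoxybenzaldehyde | COc1cccc(C=O)c1Br | starting material
2 | (1S)-1-(2-bromo-3-methoxyphenyl)but-3-en-1-ol | COc1cccc([C@@H](O)CC=C)c1Br | intermediate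
3 | tert-butyl{[(1S)-1-(2-bromo-3-methoxyphenyl)but-3-en-1-yl]oxy}dimethylsilane | COc1cccc([C@@H](O[Si](C)(C)C(C)(C)C)CC=C)c1Br | intermediate
4 | (4S)-4-(2-bromo-3-methoxyphenyl)-4-(tert-butyldimethylsilyloxy)butanal | COc1cccc([C@@H](O[Si](C)(C)C(C)(C)C)CCC=O)c1Br | intermediate
5 | naphthalene-1,8-diol | Oc1cccc2cccc(O)c12 | starting material
6 | 8-methoxynaphthalen-1-ol | COc1cccc2cccc(O)c12 | intermediate
7 | 4-iodo-8-methoxynaphthalen-1-ol | COc1cccc2c(I)ccc(O)c12 | intermediate
8 | 4-iodo-8-methoxynaphthalen-1-yl pivalate | COc1cccc2c(I)ccc(OC(=O)C(C)(C)C)c12 | intermediate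
9 | [5-methoxy-4-(pivaloyloxy)naphthalen-1-yl]magnesium chloride, LiCl complex | COc1cccc2c([Mg]Cl)ccc(OC(=O)C(C)(C)C)c12.[Li+].[Cl-] | intermediate (not isolated)
10 | (4S)-4-(2-bromo-3-methoxyphenyl)-4-(tert-butyldimethylsilyloxy)-1-[5-methoxy-4-(pivaloyloxy)naphthalen-1-yl]butan-1-ol, both C1 epimers | COc1cccc([C@@H](O[Si](C)(C)C(C)(C)C)CCC(O)c2ccc(OC(=O)C(C)(C)C)c3c(OC)cccc23)c1Br | intermediate
11 | (1S)-1-(2-bromo-3-methoxyphenyl)-1-(tert-butyldimethylsilyloxy)-4-chloro-4-[5-methoxy-4-(pivaloyloxy)naphthalen-1-yl]butane, both C4 epimers | COc1cccc([C@@H](O[Si](C)(C)C(C)(C)C)CCC(Cl)c2ccc(OC(=O)C(C)(C)C)c3c(OC)cccc23)c1Br | intermediate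
12 | (1S,4S)-1-(tert-butyldimethylsilyloxy)-5-methoxy-4-[5-methoxy-4-(pivaloyloxy)naphthalen-1-yl]-1,2,3,4-tetrahydronaphthalene (cis) | COc1cccc2c1[C@H](c1ccc(OC(=O)C(C)(C)C)c3c(OC)cccc13)CC[C@@H]2O[Si](C)(C)C(C)(C)C | intermediate
13 | 4-[(1S,4S)-4-hydroxy-8-methoxy-1,2,3,4-tetrahydronaphthalen-1-yl]-8-methoxynaphthalen-1-yl pivalate | COc1cccc2c1[C@H](c1ccc(OC(=O)C(C)(C)C)c3c(OC)cccc13)CC[C@@H]2O | intermediate
14 | (1S,4S)-4-(4-hydroxy-5-methoxynaphthalen-1-yl)-5-methoxy-1,2,3,4-tetrahydronaphthalen-1-ol | COc1cccc2c1[C@H](c1ccc(O)c3c(OC)cccc13)CC[C@@H]2O | target

## Step count and least certain steps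

Total: 11 steps. Longest linear sequence: 8 steps (steps 1–3 followed by 7–11; the naphthalene branch, steps 4–6 followed by 7–11, is equally long).

**Step 9 (key step).**
- Most likely to go wrong: poor facial selectivity at C4 if the ligand's preference and the conformational bias of the C1 silyloxy group oppose each other. The cis half-chair (naphthyl pseudoaxial, silyloxy pseudoequatorial) and the trans half-chair (both pseudoaxial) should lie close in energy, so a substrate bias toward trans cannot be excluded.
- Second concern: slow insertion into the di-ortho-substituted C–Br bond, which would let dimerisation or reduction of the benzylic radical, or loss of HCl, outrun the ring closure.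
- Fallback: C1 can be corrected after ring closure whereas C4 cannot, so the sense of substrate induction is used rather than opposed.
  - Setting out from 1, allylation with the enantiomeric borane, (+)-Ipc2B(allyl), should give (1R)-1-(2-bromo-3-methoxyphenyl)but-3-en-1-ol F1.
  - Silylation, hydroformylation, addition of 9 and chlorination as in steps 2, 3, 7 and 8 then lead through tert-butyl{[(1R)-1-(2-bromo-3-methoxyphenyl)but-3-en-1-yl]oxy}dimethylsilane F2, (4R)-4-(2-bromo-3-methoxyphenyl)-4-(tert-butyldimethylsilyloxy)butanal F3 and (4R)-4-(2-bromo-3-methoxyphenyl)-4-(tert-butyldimethylsilyloxy)-1-[5-methoxy-4-(pivaloyloxy)naphthalen-1-yl]butan-1-ol F4 to (1R)-1-(2-bromo-3-methoxyphenyl)-1-(tert-butyldimethylsilyloxy)-4-chloro-4-[5-methoxy-4-(pivaloyloxy)naphthalen-1-yl]butane F5.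
  - Nickel closure with the same ligand, whose (4S) preference the substrate would then reinforce, should give trans-(1R,4S)-1-(tert-butyldimethylsilyloxy)-5-methoxy-4-[5-methoxy-4-(pivaloyloxy)naphthalen-1-yl]-1,2,3,4-tetrahydronaphthalene F6.
  - TBAF/AcOH should free 4-[(1S,4R)-4-hydroxy-8-methoxy-1,2,3,4-tetrahydronaphthalen-1-yl]-8-methoxynaphthalen-1-yl pivalate F7 (the trans alcohol), and Dess–Martin periodinane should oxidise it to 4-[(1S)-8-methoxy-4-oxo-1,2,3,4-tetrahydronaphthalen-1-yl]-8-methoxynaphthalen-1-yl pivalate F8.
  - Corey–Bakshi–Shibata reduction with the (R)-methyl oxazaborolidine and BH3·SMe2, which sets the carbinol of 1-tetralones under reagent control, rejoins the route at 13.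

**Step 8.**
- Most likely to go wrong: ionisation at the naphthylmethyl carbon, at the chlorosulfite or the chloride stage, followed by loss of a proton toward the conjugated alkene or by capture of the cation by the C1 silyloxy oxygen (closure to a tetrahydrofuran with loss of the silyl group). Hydrolysis on silica is a further risk.
- Fallback: the chloride is bypassed.
  - Setting out from 10, acylation with oxalyl chloride in the presence of 2,6-lutidine and aqueous work-up should give 2-{(4S)-4-(2-bromo-3-methoxyphenyl)-4-(tert-butyldimethylsilyloxy)-1-[5-methoxy-4-(pivaloyloxy)naphthalen-1-yl]butoxy}-2-oxoacetic acid F9.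
  - As its caesium salt this is a radical precursor for metallaphotoredox arylation ([Ir(dF(CF3)ppy)2(dtbbpy)]PF6, NiBr2(dme), 4,4'-di-tert-butyl-2,2'-bipyridine, CsHCO3, dioxane/DMSO, blue light). Oxidation and loss of two molecules of CO2 generate the same C4 radical, which the arylnickel formed at C4a–Br captures.
  - The closure then runs under substrate control only, so the cis product would have to be separated by chromatography from (1S,4R)-1-(tert-butyldimethylsilyloxy)-5-methoxy-4-[5-methoxy-4-(pivaloyloxy)naphthalen-1-yl]-1,2,3,4-tetrahydronaphthalene F10 before the route is rejoined at 12.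

**Step 7.**
- Most likely to go wrong: acyl transfer from the pivalate to the isopropyl- or arylmagnesium species if the exchange is slow, or enolisation of 4 by the basic organomagnesium reagent.
- Fallback: setting out from 8 and 4, a Nozaki–Hiyama–Kishi coupling (CrCl2 in excess, NiCl2 1 mol %, DMF, rt) joins the aryl iodide and the aldehyde through a non-basic arylchromium species that tolerates esters and enolisable aldehydes. The aryl bromide of 4 is far less reactive than the iodide toward the nickel co-catalyst. The route is rejoined at 10.

**Step 5.**
- Most likely to go wrong: iodination at C2 or twice, attack on the methoxy-bearing ring at C5, and oxidation of the electron-rich iodonaphthol toward quinoid material.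
- Fallback: halogenate with the less oxidising bromine electrophile and bring in iodine only after the naphthol is masked.
  - Setting out from 6, N-bromosuccinimide in MeCN at −20 °C should give 4-bromo-8-methoxynaphthalen-1-ol F11.
  - Pivaloylation as in step 6 gives 4-bromo-8-methoxynaphthalen-1-yl pivalate F12.
  - A copper-catalysed aromatic Finkelstein exchange (CuI, trans-N,N'-dimethylcyclohexane-1,2-diamine, NaI, dioxane, 110 °C) converts it into 8, where the route is rejoined.

**Step 3.**
- Most likely to go wrong: incomplete regiocontrol (branched aldehyde) or migration of the double bond before carbonylation.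
- Fallback: setting out from 3, hydroboration with 9-BBN and oxidation with NaOH/H2O2 should give (4S)-4-(2-bromo-3-methoxyphenyl)-4-(tert-butyldimethylsilyloxy)butan-1-ol F13, and Dess–Martin oxidation of this primary alcohol rejoins the route at 4.

## Further compounds

F1 | step 9 | (1R)-1-(2-bromo-3-methoxyphenyl)but-3-en-1-ol | COc1cccc([C@H](O)CC=C)c1Br
F2 | step 9 | tert-butyl{[(1R)-1-(2-bromo-3-methoxyphenyl)but-3-en-1-yl]oxy}dimethylsilane | COc1cccc([C@H](O[Si](C)(C)C(C)(C)C)CC=C)c1Br
F3 | step 9 | (4R)-4-(2-bromo-3-methoxyphenyl)-4-(tert-butyldimethylsilyloxy)butanal | COc1cccc([C@H](O[Si](C)(C)C(C)(C)C)CCC=O)c1Br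
F4 | step 9 | (4R)-4-(2-bromo-3-methoxyphenyl)-4-(tert-butyldimethylsilyloxy)-1-[5-methoxy-4-(pivaloyloxy)naphthalen-1-yl]butan-1-ol, both C1 epimers | COc1cccc([C@H](O[Si](C)(C)C(C)(C)C)CCC(O)c2ccc(OC(=O)C(C)(C)C)c3c(OC)cccc23)c1Br
F5 | step 9 | (1R)-1-(2-bromo-3-methoxyphenyl)-1-(tert-butyldimethylsilyloxy)-4-chloro-4-[5-methoxy-4-(pivaloyloxy)naphthalen-1-yl]butane, both C4 epimers | COc1cccc([C@H](O[Si](C)(C)C(C)(C)C)CCC(Cl)c2ccc(OC(=O)C(C)(C)C)c3c(OC)cccc23)c1Br
F6 | step 9 | trans-(1R,4S)-1-(tert-butyldimethylsilyloxy)-5-methoxy-4-[5-methoxy-4-(pivaloyloxy)naphthalen-1-yl]-1,2,3,4-tetrahydronaphthalene | COc1cccc2c1[C@H](c1ccc(OC(=O)C(C)(C)C)c3c(OC)cccc13)CC[C@H]2O[Si](C)(C)C(C)(C)C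
F7 | step 9 | 4-[(1S,4R)-4-hydroxy-8-methoxy-1,2,3,4-tetrahydronaphthalen-1-yl]-8-methoxynaphthalen-1-yl pivalate (trans) | COc1cccc2c1[C@H](c1ccc(OC(=O)C(C)(C)C)c3c(OC)cccc13)CC[C@H]2O
F8 | step 9 | 4-[(1S)-8-methoxy-4-oxo-1,2,3,4-tetrahydronaphthalen-1-yl]-8-methoxynaphthalen-1-yl pivalate | COc1cccc2c1[C@H](c1ccc(OC(=O)C(C)(C)C)c3c(OC)cccc13)CCC2=O
F9 | step 8 | 2-{(4S)-4-(2-bromo-3-methoxyphenyl)-4-(tert-butyldimethylsilyloxy)-1-[5-methoxy-4-(pivaloyloxy)naphthalen-1-yl]butoxy}-2-oxoacetic acid | COc1cccc([C@@H](O[Si](C)(C)C(C)(C)C)CCC(OC(=O)C(O)=O)c2ccc(OC(=O)C(C)(C)C)c3c(OC)cccc23)c1Br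
F10 | step 8 | (1S,4R)-1-(tert-butyldimethylsilyloxy)-5-methoxy-4-[5-methoxy-4-(pivaloyloxy)naphthalen-1-yl]-1,2,3,4-tetrahydronaphthalene (trans) | COc1cccc2c1[C@@H](c1ccc(OC(=O)C(C)(C)C)c3c(OC)cccc13)CC[C@@H]2O[Si](C)(C)C(C)(C)C
F0 | step 7 | none | none
F11 | step 5 | 4-bromo-8-methoxynaphthalen-1-ol | COc1cccc2c(Br)ccc(O)c12
F12 | step 5 | 4-bromo-8-methoxynaphthalen-1-yl pivalate | COc1cccc2c(Br)ccc(OC(=O)C(C)(C)C)c12
F13 | step 3 | (4S)-4-(2-bromo-3-methoxyphenyl)-4-(tert-butyldimethylsilyloxy)butan-1-ol | COc1cccc([C@@H](O[Si](C)(C)C(C)(C)C)CCCO)c1Br
A1 | alternative 1 | 1-(4-hydroxy-5-methoxynaphthalen-1-yl)-8-methoxy-1,4-epoxy-1,2,3,4-tetrahydronaphthalene, bridge on the face of the C1 oxygen | COc1cccc2c1[C@@]1(c3ccc(O)c4c(OC)cccc34)CC[C@@H]2O1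
A2 | alternative 1 | (1S)-4-(4-hydroxy-5-methoxynaphthalen-1-yl)-5-methoxy-1,2,3,4-tetrahydronaphthalen-1-ol, either C4 epimer | COc1cccc2c1C(c1ccc(O)c3c(OC)cccc13)CC[C@@H]2O
A3 | alternative 1 | 4-[(4S)-4-hydroxy-8-methoxy-3,4-dihydronaphthalen-1(2H)-ylidene]-8-methoxynaphthalen-1(4H)-one | COc1cccc2c1C(=C1C=CC(=O)c3c(OC)cccc13)CC[C@@H]2O
A4 | alternative 2 | tert-butyl{[cis-5-methoxy-4-(5-methoxy-1,4-dihydro-1,4-epoxynaphthalen-1-yl)-1,2,3,4-tetrahydronaphthalen-1-yl]oxy}dimethylsilane, bridgehead diastereomers | COc1cccc2c1[C@H](C34OC(C=C3)c3c(OC)cccc34)CC[C@@H]2O[Si](C)(C)C(C)(C)C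
A5 | alternative 2 | 2-[cis-4-(tert-butyldimethylsilyloxy)-8-methoxy-1,2,3,4-tetrahydronaphthalen-1-yl]furan | COc1cccc2c1[C@H](c1ccco1)CC[C@@H]2O[Si](C)(C)C(C)(C)C
A6 | alternative 2 | 3-methoxybenzyne | COC1=CC=CC#C1
A7 | alternative 3 | (4S)-5-methoxy-4-[5-methoxy-4-(triisopropylsilyloxy)naphthalen-1-yl]-3,4-dihydronaphthalen-1(2H)-one | COc1cccc2c1[C@H](c1ccc(O[Si](C(C)C)(C(C)C)C(C)C)c3c(OC)cccc13)CCC2=O
A8 | alternative 3 | {4-[(1S)-1-(2-bromo-6-methoxyphenyl)prop-2-en-1-yl]-8-methoxynaphthalen-1-yl}oxy-triisopropylsilane | COc1cccc(Br)c1[C@H](c1ccc(O[Si](C(C)C)(C(C)C)C(C)C)c3c(OC)cccc13)C=C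
A9 | alternative 3 | 9-BBN adduct of A8, boron on the terminal carbon | COc1cccc(Br)c1[C@H](c1ccc(O[Si](C(C)C)(C(C)C)C(C)C)c3c(OC)cccc13)CCB1C2CCCC1CCC2
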